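An easy step stands first in this flask: starting material going to dormant form and back, with no partner.

starting material 0.50 M; reagent in the second phase 0.900 equiv; time 4.0 min; volume of the second phase over the first 0.25

    reagent in the reaction phase + target → over-reacted product (k1 = 0.033 M⁻¹ s⁻¹)
    reagent in the reaction phase ⇌ reagent in the second phase, rate k2*([reagent in the reaction phase] - [reagent in the second phase]/K2) per volume of the first phase (K2 = 1.8, k2 = 0.012 s⁻¹)
    2 reagent in the reaction phase → self-condensation product (k3 = 0.039 M⁻¹ s⁻¹)
    starting material ⇌ dormant form (K4 = 3.5, k4 = 0.044 s⁻¹)
    starting material → decomposition product (k5 = 8.7 × 10⁻⁵ s⁻¹)
    starting material + reagent in the reaction phase → target (k6 = 0.028 M⁻¹ s⁻¹)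

- for a step with 2 of a species take k times the square, and two of it per event
- in the second phase: reagent in the second phase; everything else is in the first
- charges count per volume of the first phase; a concentration in a rate is the amount of a species over the volume of its own phase; every rate counts per litre of the first phase
- what has gone from starting material into another species counts as reacted, even if it can come back
- run time (flask): 4.0 min

- amount of target at 4.0 min, in percent of the starting material charged
- part of the starting material charged that has reacted at 4.0 min

This pair relaxes with a half-life of 0.204 min, far shorter than the run of 4.0 min, so [dormant form]/[starting material] can be frozen at 3.5 (a pre-equilibrium), and the two form one pool. The free share, the part of that pool standing as starting material, is 22.2%. Dormant form counts as reacted, so the reacted part is one minus the free share times the pool left.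

The opposite outcome, free starting material drained well below that share of the pool, asks the target-forming step to outrun the relaxation. Even this flask's whole reagent charge of 0.450 M, counted as standing in the reaction phase, gives starting material a pseudo-first-order constant of 0.0126 s⁻¹, while the relaxation runs at 0.0566 s⁻¹, 4.49 times faster.

Once relaxed, the pool leaks to target at the target-step constant times [reagent in the reaction phase] times the free share. With the pool intact, the reckoning gives this flask 77.8% reacted. With [reagent in the reaction phase] held at the partition level of the whole charge, 0.310 M, it gives 86.0%. The reckoning commits to that bracket, as an estimate and not as a bound.

The forecast put target at 10.8% (9.8% to 11.9%) and the reacted part at 82.2% (81% to 83.3%), in its words “counting dormant form as reacted”. The simulation gives 10.8% and 82.2%, the latter inside the bracket.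

Ten times the time still changes this flask a little: at 40.0 min [reagent in the reaction phase] has fallen from 0.0550 M to 6.09 × 10⁻⁵ M, target stands at 12.2%, decomposition product has grown from 0.509% to 3.62%, and the reacted part has moved by 1.7 percentage points to 83.9%. The free share still reads it: the products leave a pool of 72.4%, which gives 83.9% reacted.

For the neighbour flask with 0.12 M of starting material, the same free share puts the estimated reacted part between 77.8% and 80.1%. The simulation gives 79.9%, with target at 6.14%.

The rate constants were set for the occasion; the result is computed.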